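**Plan**
1. Numbering: ring A is C1 (OMe), C2–C5 (four Br), C6 (bridging O). Ring B is C1' (bridging O), C2'-H, C3'-Br, C4'-H, C5'-Br, C6' (OH).
2. Enabling feature: C2, C3, C4 and C5 of ring A all carry Br, and each sits ortho or para to the oxygen on C1 or on C6, while ring B must keep C2'-H and C4'-H. Ring A can therefore be filled completely by electrophilic bromination once ring B is made inert.
3. Cuts, in retrosynthetic order: the O–H at C6' is masked as O–SO2CF3; the four bonds C2–Br, C3–Br, C4–Br and C5–Br are cut together; then the sulfonate S–O bond; C5'–Br; C6'–O (back to C6'–CHO); the bridging O–C1' bond.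
4. Forward: no ring is built. Guaiacol (ring A) and 4-bromo-2-fluorobenzaldehyde (ring B, bringing C3'-Br) are joined first by SNAr while neither is crowded. CHO then becomes OH, the phenol directs C5'-Br, triflation silences ring B, ring A takes four Br, and the triflate is removed.
5. Stereochemistry: the target has no stereocentre and no configurationally stable axis, so nothing has to be set.

Key step: step 5

Remark on the chemistry: the two ring B bromines stand ortho or para to C2' and C4' and so deactivate these positions only weakly. The sulfonate is therefore taken as the triflate, the strongest common oxygen-bound acceptor, rather than a mesylate or tosylate. C3'-Br is bought with the aldehyde because a second bromination of the phenol ring with free Br2 would have to compete with ring A.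

Step 1
Reactants: 1 guaiacol (2-methoxyphenol); 2 4-bromo-2-fluorobenzaldehyde
Product: 3 4-bromo-2-(2-methoxyphenoxy)benzaldehyde
Conditions: K2CO3 (1.5 equiv), DMF, 110 °C
Reagents that add atoms: none
Why: Nucleophilic aromatic substitution (SNAr, addition–elimination), in which the ortho-formyl group stabilises the Meisenheimer adduct at C–F, fluoride is displaced far faster than the para-bromide because addition is rate-limiting, and both partners are still uncrowded, so the bridging O–C1' bond should form cleanly.

Step 2
Reactants: 3 4-bromo-2-(2-methoxyphenoxy)benzaldehyde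
Product: 5 4-bromo-2-(2-methoxyphenoxy)phenol, via aryl formate 4 (not isolated)
Conditions: mCPBA (1.5 equiv), CH2Cl2, rt to reflux; aq. Na2S2O3/NaHCO3 wash; then K2CO3 (0.2 equiv), MeOH, rt
Reagents that add atoms: mCPBA (3-chloroperbenzoic acid), OOC(=O)c1cccc(Cl)c1
Why: Baeyer–Villiger oxidation of an ortho-aryloxybenzaldehyde (the peracid form of the Dakin reaction), in which the aryl group, enriched by its ortho oxygen, migrates in the Criegee adduct in preference to hydride to give formate 4, and mild methanolysis then frees the phenol while the aryl bromide, the methyl ether and the diaryl ether stay inert.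

Step 3
Reactants: 5 4-bromo-2-(2-methoxyphenoxy)phenol
Product: 6 2,4-dibromo-6-(2-methoxyphenoxy)phenol
Conditions: NBS (1.0 equiv, slow addition), iPr2NH (15 mol %), CH2Cl2, 0 °C to rt, dark
Reagents that add atoms: N-bromosuccinimide, O=C1CCC(=O)N1Br
Why: Amine-catalysed ortho-bromination of a phenol with NBS, in which the N-bromoamine made in situ is too weak an electrophile for anisole-type rings in CH2Cl2 and delivers bromine only within its hydrogen-bonded pair with the phenol, whose para position already holds C3'-Br and whose one free ortho position is C5', so ring A should stay untouched although it is the more reactive ring toward free Br2.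

Step 4
Reactants: 6 2,4-dibromo-6-(2-methoxyphenoxy)phenol
Product: 7 2,4-dibromo-6-(2-methoxyphenoxy)phenyl trifluoromethanesulfonate
Conditions: Tf2O (1.2 equiv), pyridine (2.5 equiv), CH2Cl2, 0 °C to rt
Reagents that add atoms: trifluoromethanesulfonic anhydride (Tf2O), O=S(=O)(OS(=O)(=O)C(F)(F)F)C(F)(F)F
Why: O-Sulfonylation of a phenol, in which the acidic di-ortho-substituted phenol is triflated readily by Tf2O with pyridine and the resulting OSO2CF3 group is inert to Br2, HBr and FeBr3 and places a strong acceptor meta to C2' and C4'.

Step 5
Reactants: 7 2,4-dibromo-6-(2-methoxyphenoxy)phenyl trifluoromethanesulfonate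
Product: 9 2,4-dibromo-6-(2,3,4,5-tetrabromo-6-methoxyphenoxy)phenyl trifluoromethanesulfonate, via ring A dibromide 8 (not isolated)
Conditions: Br2 (2.1 equiv), ClCH2CH2Cl, 0 °C; then FeBr3 (15 mol %), Br2 (2.3 equiv), 0 to 50 °C, dark, N2 sweep; aq. NaHSO3
Reagents that add atoms: bromine, BrBr
Why: Each of the four C–Br bonds forms by electrophilic aromatic substitution: Br2, polarised by FeBr3 in the later rounds, adds to ring A to give an arenium ion stabilised by the oxygen ortho or para to the attacked carbon (O on C1 for C2 and C4, the bridging O on C6 for C3 and C5), and loss of the proton as HBr restores the arene. The closest known reaction type is the Lewis-acid-promoted exhaustive bromination of catechol diethers such as veratrole to their tetrabromides. C4 and C3, para to the two oxygens, should react with Br2 alone at 0 °C to give dibromide 8, which keeps the Lewis acid away from the electron-rich stage, and the flanked positions C2 and C5 then fill under FeBr3 on warming. No ring closes and no stereocentre is created. The selectivity needed is between the rings, because C2'-H and C4'-H are ortho and para to the bridging oxygen: it is secured by the triflate, a strong acceptor meta to both positions, by the two bromines already on ring B, by the shielding of C4' between Br on C3' and C5' and of C2' between Br on C3' and the twisted ring A, and by the methoxy oxygen, a second and better donor that only ring A owns. Br2 is held to a small excess over four equivalents and HBr is swept out with N2, so that a seventh substitution and cleavage of the O–CH3 bond stay slow.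

Step 6
Reactants: 9 2,4-dibromo-6-(2,3,4,5-tetrabromo-6-methoxyphenoxy)phenyl trifluoromethanesulfonate
Product: 10 2,4-dibromo-6-(2,3,4,5-tetrabromo-6-methoxyphenoxy)phenol (CNP0266381.0)
Conditions: Et4NOH (35% aq., 2.5 equiv), 1,4-dioxane, rt; then 1 M HCl
Reagents that add atoms: none
Why: Hydrolytic S–O cleavage of an aryl triflate, in which hydroxide attacks sulfur and expels the well-stabilised 2,4-dibromo-6-aryloxyphenoxide at room temperature, conditions under which the aryl bromides, the methyl ether and the diaryl ether persist, and methanol is left out so that no methylating agent can arise from the triflyl group.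

**Compound list**
1 | guaiacol (2-methoxyphenol) | COc1ccccc1O | starting material
2 | 4-bromo-2-fluorobenzaldehyde | O=Cc1ccc(Br)cc1F | starting material
3 | 4-bromo-2-(2-methoxyphenoxy)benzaldehyde | COc1ccccc1Oc1cc(Br)ccc1C=O | intermediate
4 | 4-bromo-2-(2-methoxyphenoxy)phenyl formate (not isolated) | COc1ccccc1Oc1cc(Br)ccc1OC=O | intermediate
5 | 4-bromo-2-(2-methoxyphenoxy)phenol | COc1ccccc1Oc1cc(Br)ccc1O | intermediate
6 | 2,4-dibromo-6-(2-methoxyphenoxy)phenol | COc1ccccc1Oc1cc(Br)cc(Br)c1O | intermediate
7 | 2,4-dibromo-6-(2-methoxyphenoxy)phenyl trifluoromethanesulfonate | COc1ccccc1Oc1cc(Br)cc(Br)c1OS(=O)(=O)C(F)(F)F | intermediate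
8 | 2,4-dibromo-6-(4,5-dibromo-2-methoxyphenoxy)phenyl trifluoromethanesulfonate (not isolated) | COc1cc(Br)c(Br)cc1Oc1cc(Br)cc(Br)c1OS(=O)(=O)C(F)(F)F | intermediate
9 | 2,4-dibromo-6-(2,3,4,5-tetrabromo-6-methoxyphenoxy)phenyl trifluoromethanesulfonate | COc1c(Br)c(Br)c(Br)c(Br)c1Oc1cc(Br)cc(Br)c1OS(=O)(=O)C(F)(F)F | intermediate
10 | 2,4-dibromo-6-(2,3,4,5-tetrabromo-6-methoxyphenoxy)phenol | COc1c(Br)c(Br)c(Br)c(Br)c1Oc1cc(Br)cc(Br)c1O | target

Total step count: 6. Longest linear sequence: 6 steps (1 and 2 to 10).

**Steps most likely to fail**

Step 5. Discrimination between the rings may fade near the end. The last substitution on ring A is slowed by three bromines and by the methoxy group being twisted out of conjugation. Attack on ring B, stalling short of four bromines, or Lewis-acid-assisted loss of the O-methyl group may then intervene. The fallback sets out from 1 and returns at 9. Ring A is brominated before the ether exists, and the crowded ether bond is then made by metal-free O-arylation with a diaryliodonium salt, a reaction type that accepts di-ortho-substituted, weakly nucleophilic phenoxides. Guaiacol 1 with excess Br2 in AcOH (rt to 60 °C) should give 2,3,4,5-tetrabromo-6-methoxyphenol F1. Commercial 2,4-dibromophenol is iodinated at its one free ortho position (NIS, TsOH, MeCN) to 2,4-dibromo-6-iodophenol F2. This is triflated (Tf2O, pyridine) to 2,4-dibromo-6-iodophenyl trifluoromethanesulfonate F3. Oxidation with mCPBA and TsOH in MeCN, followed by 1,3,5-trimethoxybenzene, should give [3,5-dibromo-2-(trifluoromethylsulfonyloxy)phenyl](2,4,6-trimethoxyphenyl)iodonium 4-methylbenzenesulfonate F4. The potassium salt of F1 (K2CO3, MeCN, 40 °C) should take over the electron-poor aryl group of F4 by ligand coupling, with the trimethoxyphenyl group leaving as the aryl iodide. This gives 9 directly.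

Step 3. Bromine may be consumed by ring A, whose positions para to the two oxygens are intrinsically more reactive toward any free Br2 than the remaining ortho position of the bromophenol. Ring B would then be left incompletely substituted, and that gap cannot be closed after triflation. The fallback sets out from 5 and returns at 8, and it gives up the discrimination altogether. Br2 (3.1 equiv) with NaOAc in AcOH–CH2Cl2 at rt should fill the three most activated positions (C5', C4 and C3). It should stop there for lack of a Lewis acid, giving 2,4-dibromo-6-(4,5-dibromo-2-methoxyphenoxy)phenol F5. Triflation (Tf2O, pyridine, CH2Cl2) gives 8, isolated in this case, which enters the FeBr3 stage of step 5.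

Step 2. Hydride rather than aryl migration in the Criegee adduct, encouraged by the para-bromine, would over-oxidise the aldehyde to the acid level instead of inserting oxygen. The fallback sets out from 1 and returns at 5, and it uses a methyl ketone, which has no hydrogen on the carbonyl carbon. SNAr of 1 on commercial 1-(4-bromo-2-fluorophenyl)ethanone (K2CO3, DMF, 120 °C) should give 1-[4-bromo-2-(2-methoxyphenoxy)phenyl]ethanone F6. Baeyer–Villiger oxidation (mCPBA, cat. CF3CO2H, CH2Cl2), with aryl migrating in preference to methyl, should give 4-bromo-2-(2-methoxyphenoxy)phenyl acetate F7. Methanolysis (K2CO3, MeOH) then gives 5.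

**Further compounds**
F1 | step 5 | 2,3,4,5-tetrabromo-6-methoxyphenol | COc1c(O)c(Br)c(Br)c(Br)c1Br
F2 | step 5 | 2,4-dibromo-6-iodophenol | Oc1c(Br)cc(Br)cc1I
F3 | step 5 | 2,4-dibromo-6-iodophenyl trifluoromethanesulfonate | O=S(=O)(Oc1c(Br)cc(Br)cc1I)C(F)(F)F
F4 | step 5 | [3,5-dibromo-2-(trifluoromethylsulfonyloxy)phenyl](2,4,6-trimethoxyphenyl)iodonium 4-methylbenzenesulfonate | COc1cc(OC)c([I+]c2cc(Br)cc(Br)c2OS(=O)(=O)C(F)(F)F)c(OC)c1.Cc1ccc(cc1)S(=O)(=O)[O-]
F5 | step 3 | 2,4-dibromo-6-(4,5-dibromo-2-methoxyphenoxy)phenol | COc1cc(Br)c(Br)cc1Oc1cc(Br)cc(Br)c1O
F6 | step 2 | 1-[4-bromo-2-(2-methoxyphenoxy)phenyl]ethanone | COc1ccccc1Oc1cc(Br)ccc1C(C)=O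
F7 | step 2 | 4-bromo-2-(2-methoxyphenoxy)phenyl acetate | COc1ccccc1Oc1cc(Br)ccc1OC(C)=O
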